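The route rests on disconnecting the C5–C6 bond of the five-membered ring (ring atoms C2–C6, carotenoid numbering). The vicinal pair C5 (methyl-bearing tertiary carbinol) and C6 (carrying C7), with the C5 hydroxyl trans to C7, is the 4-hydroxy-5-substituted cyclopentenone pattern that a 5-methyl-2-furyl carbinol gives on acid-mediated rearrangement. In one operation an enantioselective oxa-Piancatelli reaction closes the carbocycle, forms C5–C6 and sets both stereocentres, leaving a C2 ketone as the handle for the C1 arm. The precursor is racemic 2-(benzyloxy)-1-(5-methylfuran-2-yl)ethanol, made in one step. A lactone lock then fixes C2, and C5 plus C25 olefination chemistry completes the polyene.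

Key step: step 2

Assumption and remark: the (R)-configured acid is taken to be the antipode that leads to (4R,5S)-7, and the (S)-acid is used if experiment shows the opposite sense of induction; carotenoid locants are used throughout (ring C2–C6, C1 = carbinol carbon of the side arm, C7 = first chain carbon, primed locants for the acyclic half), and benzyl is kept on O7 because it is acid-stable, cannot act as a neighbouring group and is cleaved in the hydrogenation of step 7.

Step 1
Reactants: 1 2-methylfuran; 2 2-(benzyloxy)acetaldehyde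
Product: 4 rac-2-(benzyloxy)-1-(5-methylfuran-2-yl)ethan-1-ol, via 5-methyl-2-furyllithium 3 (not isolated)
Conditions: n-BuLi, THF, 0 °C; then 2, −78 °C to 0 °C; H2O quench
Reagents that add atoms: none
Why: Lithiation of the furan at its only free position next to oxygen and 1,2-addition of the aryllithium to the aldehyde (organolithium carbonyl addition) give the furyl carbinol, whose stereocentre needs no control because step 2 erases it.

Step 2
Reactants: 4 rac-2-(benzyloxy)-1-(5-methylfuran-2-yl)ethan-1-ol
Product: 7 (4R,5S)-5-[(benzyloxy)methyl]-4-hydroxy-4-methylcyclopent-2-en-1-one, via furfuryl cation 5 (not isolated), via hydroxypentadienyl cation 6 (not isolated)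
Conditions: (R)-3,3'-bis(2,4,6-triisopropylphenyl)-1,1'-binaphthyl-2,2'-diyl N-triflylphosphoramide (10 mol%), water-saturated toluene, 40 °C
Reagents that add atoms: water, O
Why: Proposed new method: the strong chiral acid ionises the carbinol to furfuryl cation 5, water adds at the methyl-bearing furan carbon (future C5), the hemiketal opens to the 1,4-dihydroxypentadienyl cation 6, and a thermally allowed conrotatory 4π electrocyclisation joins the two termini to form C5–C6 and the five-membered carbocycle, the former furan oxygen becoming the C2 ketone; the closest known reaction types are the racemic Piancatelli rearrangement of 5-methyl-2-furyl carbinols and the chiral phosphoric acid catalysed aza-Piancatelli and Nazarov cyclisations, and what is new is enantiocontrol with water as the nucleophile. The only ring is closed by this electrocyclisation of the U-shaped cation, not by a polar cyclisation. C6 is set relative to C5 by conrotation of the conformer that carries the C5 hydroxyl and the CH2OBn group outside (methyl inside), which puts the hydroxyl trans to C7, and C5 is set in the absolute sense by the direction of conrotation, which the chiral phosphoramidate anion, hydrogen-bonded to the hydroxyls of 6 in a contact ion pair, has to bias. Both enantiomers of 4 give the same achiral cation 5, so the racemate is converted enantioconvergently, and the water consumed is regenerated on ionisation, so a trace suffices. The step needs water to attack C5 and not the carbinol carbon (that path only returns 4), ring closure to outrun tautomerisation of 6 to the acyclic ene-dione, and the product to escape acid-induced dehydration or C6 epimerisation; the donor methyl group (which also blocks furan α-alkylation), the non-participating benzyl ether, the apolar medium with little water and the mild temperature are meant to secure these.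

Step 3
Reactants: 7 (4R,5S)-5-[(benzyloxy)methyl]-4-hydroxy-4-methylcyclopent-2-en-1-one
Product: 8 (4R,5S)-5-[(benzyloxy)methyl]-4-methyl-4-[(triethylsilyl)oxy]cyclopent-2-en-1-one
Conditions: Et3SiOTf, 2,6-lutidine, CH2Cl2, −78 °C to −40 °C
Reagents that add atoms: triethylsilyl trifluoromethanesulfonate, CC[Si](CC)(CC)OS(=O)(=O)C(F)(F)F
Why: Silyl triflate silylation with a hindered pyridine base caps the tertiary C5 hydroxyl without touching C6, which removes the β-hydroxy ketone liabilities (retro-aldol cleavage, elimination, transposition to the 2-substituted enone) before any basic step.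

Step 4
Reactants: 8 (4R,5S)-5-[(benzyloxy)methyl]-4-methyl-4-[(triethylsilyl)oxy]cyclopent-2-en-1-one
Product: 9 (2S,3R)-2-[(benzyloxy)methyl]-3-methyl-3-[(triethylsilyl)oxy]cyclopentan-1-one
Conditions: H2 (1 atm), 5% Pd/C, pyridine (0.5 equiv), EtOAc, rt
Reagents that add atoms: none
Why: Heterogeneous catalytic hydrogenation saturates the cis-disubstituted C3=C4 enone bond while pyridine poisons the catalyst towards benzyl ether hydrogenolysis (a documented chemoselectivity), and no stereocentre is made or endangered under these near-neutral conditions.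

Step 5
Reactants: 9 (2S,3R)-2-[(benzyloxy)methyl]-3-methyl-3-[(triethylsilyl)oxy]cyclopentan-1-one
Product: 11 (4R,5S)-5-[(benzyloxy)methyl]-4-methyl-4-[(triethylsilyl)oxy]cyclopent-1-en-1-yl trifluoromethanesulfonate, via lithium enolate 10 (not isolated)
Conditions: LiN(i-Pr)2, THF, −78 °C; then PhNTf2, −78 °C to 0 °C
Reagents that add atoms: N-phenylbis(trifluoromethanesulfonimide), O=S(=O)(N(c1ccccc1)S(=O)(=O)C(F)(F)F)C(F)(F)F
Why: Kinetic deprotonation by the hindered amide at the C3 methylene (C6–H is tertiary and shielded by the quaternary C5) followed by O-sulfonylation of the enolate gives the C2=C3 enol triflate regioselectively, so C6 is not enolised and neither β-leaving group is expelled.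

Step 6
Reactants: 11 (4R,5S)-5-[(benzyloxy)methyl]-4-methyl-4-[(triethylsilyl)oxy]cyclopent-1-en-1-yl trifluoromethanesulfonate
Product: 12 methyl (4R,5S)-5-[(benzyloxy)methyl]-4-methyl-4-[(triethylsilyl)oxy]cyclopent-1-ene-1-carboxylate
Conditions: Pd(OAc)2 (5 mol%), PPh3 (10 mol%), CO (1 atm), MeOH, Et3N, DMF, 50 °C
Reagents that add atoms: carbon monoxide, [C-]#[O+]; methanol, CO
Why: Palladium-catalysed methoxycarbonylation of an enol triflate (oxidative addition to zerovalent palladium, CO insertion, methanolysis of the acylpalladium) attaches C1 as an ester at C2 under mild base that leaves the silyl and benzyl ethers intact.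

Step 7
Reactants: 12 methyl (4R,5S)-5-[(benzyloxy)methyl]-4-methyl-4-[(triethylsilyl)oxy]cyclopent-1-ene-1-carboxylate
Product: 13 methyl (2S,3R)-2-(hydroxymethyl)-3-methyl-3-[(triethylsilyl)oxy]cyclopentane-1-carboxylate as a mixture of C1 epimers
Conditions: H2 (3 atm), 10% Pd/C, EtOAc/MeOH, rt
Reagents that add atoms: none
Why: One catalytic hydrogenation saturates the conjugated C2=C3 bond and hydrogenolyses the benzyl ether; hydrogen is expected to add mainly anti to the C6 side chain to give the cis hydroxy ester, but the C2 configuration is left open here because step 8 corrects it.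

Step 8
Reactants: 13 methyl (2S,3R)-2-(hydroxymethyl)-3-methyl-3-[(triethylsilyl)oxy]cyclopentane-1-carboxylate as a mixture of C1 epimers
Product: 14 (3aS,4R,6aR)-4-methyl-4-[(triethylsilyl)oxy]hexahydro-1H-cyclopenta[c]furan-1-one
Conditions: KOt-Bu (0.2 equiv), THF, 0 °C to rt; AcOH quench
Reagents that add atoms: none
Why: Alkoxide-catalysed epimerisation at C2 through the ester enolate and intramolecular transesterification funnel both epimers into the γ-lactone, because only the ester cis to the C7 hydroxymethyl can close the bicyclo[3.3.0] ring (thermodynamic lactonisation), which sets C2 as R and cis to C7 while C5 and C6 carry no acidic hydrogen at this stage.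

Step 9
Reactants: 14 (3aS,4R,6aR)-4-methyl-4-[(triethylsilyl)oxy]hexahydro-1H-cyclopenta[c]furan-1-one
Product: 16 2-[(1R,2S,3R)-2-(hydroxymethyl)-3-methyl-3-[(triethylsilyl)oxy]cyclopentyl]propan-2-ol, via methyl ketone alkoxide 15 (not isolated)
Conditions: MeLi (4 equiv), THF, −78 °C to 0 °C; H2O quench
Reagents that add atoms: methyllithium, [Li]C
Why: Twofold addition of methyllithium to the lactone (acyl substitution to the methyl ketone, then carbonyl addition) builds the C1 carbinol with both methyl groups and frees the C7 hydroxyl, the low temperature letting addition outrun enolisation so that C2 keeps its configuration.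

Step 10
Reactants: 16 2-[(1R,2S,3R)-2-(hydroxymethyl)-3-methyl-3-[(triethylsilyl)oxy]cyclopentyl]propan-2-ol
Product: 17 (1R,2S,3R)-3-methyl-3-[(triethylsilyl)oxy]-1-{2-[(triethylsilyl)oxy]propan-2-yl}-2-{[(triethylsilyl)oxy]methyl}cyclopentane
Conditions: Et3SiOTf (3 equiv), 2,6-lutidine, CH2Cl2, −78 °C to 0 °C
Reagents that add atoms: triethylsilyl trifluoromethanesulfonate, CC[Si](CC)(CC)OS(=O)(=O)C(F)(F)F
Why: Exhaustive silylation with the silyl triflate masks the new tertiary C1 hydroxyl (which would otherwise trap the C7 aldehyde as a lactol) and also converges any material whose C5 silyl group has migrated or been lost onto one tris-silyl ether.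

Step 11
Reactants: 17 (1R,2S,3R)-3-methyl-3-[(triethylsilyl)oxy]-1-{2-[(triethylsilyl)oxy]propan-2-yl}-2-{[(triethylsilyl)oxy]methyl}cyclopentane
Product: 18 (1R,2R,5R)-2-methyl-2-[(triethylsilyl)oxy]-5-{2-[(triethylsilyl)oxy]propan-2-yl}cyclopentane-1-carbaldehyde
Conditions: (COCl)2, DMSO, CH2Cl2, −78 °C to −30 °C; then i-Pr2NEt, −78 °C to 0 °C
Reagents that add atoms: none
Why: Under Swern conditions the chlorodimethylsulfonium ion cleaves only the primary triethylsilyl ether and oxidises it in the same flask to the aldehyde (known selective oxidative desilylation), the hindered amine and low temperature protecting the C6 stereocentre next to the new carbonyl.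

Step 12
Reactants: 18 (1R,2R,5R)-2-methyl-2-[(triethylsilyl)oxy]-5-{2-[(triethylsilyl)oxy]propan-2-yl}cyclopentane-1-carbaldehyde; 19 diethyl [(2E)-3-cyano-2-methylprop-2-en-1-yl]phosphonate
Product: 21 (2E,4E)-3-methyl-5-[(1R,2R,5R)-2-methyl-2-[(triethylsilyl)oxy]-5-{2-[(triethylsilyl)oxy]propan-2-yl}cyclopentyl]penta-2,4-dienenitrile, via lithiated phosphonate 20 (not isolated)
Conditions: 19, LiN(SiMe3)2, THF, −78 °C; then 18, −78 °C to 0 °C
Reagents that add atoms: none
Why: Horner–Wadsworth–Emmons olefination with the preformed, weakly basic vinylogous cyanophosphonate anion should add to the aldehyde faster than it enolises it and gives the E C7=C8 bond by the usual thermodynamic control of stabilised phosphonates, the 9E isomer being separated from any 9Z material by chromatography.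

Step 13
Reactants: 21 (2E,4E)-3-methyl-5-[(1R,2R,5R)-2-methyl-2-[(triethylsilyl)oxy]-5-{2-[(triethylsilyl)oxy]propan-2-yl}cyclopentyl]penta-2,4-dienenitrile
Product: 23 (2E,4E)-3-methyl-5-[(1R,2R,5R)-2-methyl-2-[(triethylsilyl)oxy]-5-{2-[(triethylsilyl)oxy]propan-2-yl}cyclopentyl]penta-2,4-dienal, via aluminium imine 22 (not isolated)
Conditions: i-Bu2AlH, toluene, −78 °C; then wet SiO2, 0 °C
Reagents that add atoms: water, O
Why: Diisobutylaluminium hydride adds once to the conjugated nitrile to give the N-aluminio imine, which wet silica hydrolyses to the dienal (the standard nitrile-to-aldehyde reduction of retinoid chemistry) without touching the silyl ethers or the olefin geometry.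

Step 14
Reactants: 24 pseudoionone
Product: 25 rac-(4E,6E)-3,7,11-trimethyldodeca-1,4,6,10-tetraen-3-ol
Conditions: CH2=CHMgBr, THF, 0 °C; H2O quench
Reagents that add atoms: vinylmagnesium bromide, C=C[Mg]Br
Why: Grignard 1,2-addition of the vinyl nucleophile to the methyl ketone of the dienone gives the tertiary allylic alcohol, whose stereocentre is irrelevant because it is lost in step 15.

Step 15
Reactants: 25 rac-(4E,6E)-3,7,11-trimethyldodeca-1,4,6,10-tetraen-3-ol
Product: 26 [(2E,4E,6E)-3,7,11-trimethyldodeca-2,4,6,10-tetraen-1-yl]triphenylphosphonium bromide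
Conditions: PPh3·HBr, MeOH, rt; crystallisation
Reagents that add atoms: triphenylphosphine hydrobromide, [Br-].c1ccc(cc1)[PH+](c1ccccc1)c1ccccc1
Why: Acid ionises the tertiary allylic alcohol and triphenylphosphine captures the delocalised cation at its unhindered primary terminus (allylic transposition, the standard entry to carotenoid Wittig salts), giving the fully conjugated and thermodynamically preferred E trisubstituted olefin.

Step 16
Reactants: 26 [(2E,4E,6E)-3,7,11-trimethyldodeca-2,4,6,10-tetraen-1-yl]triphenylphosphonium bromide; 27 (2E,4E,6E)-2,7-dimethylocta-2,4,6-trienedial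
Product: 29 (2E,4E,6E,8E,10E,12E,14E)-2,7,11,15,19-pentamethylicosa-2,4,6,8,10,12,14,18-octaenal, via phosphorus ylide 28 (not isolated)
Conditions: NaOMe, MeOH/CH2Cl2, 0 °C to rt, 26 added slowly to 27 (2.5 equiv); crystallisation
Reagents that add atoms: none
Why: Wittig olefination of the allylic ylide with one formyl group of the dialdehyde, kept in excess to favour mono-olefination, forms C11'=C12', the all-E aldehyde being the crystalline isomer that is isolated.

Step 17
Reactants: 29 (2E,4E,6E,8E,10E,12E,14E)-2,7,11,15,19-pentamethylicosa-2,4,6,8,10,12,14,18-octaenal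
Product: 30 (2E,4E,6E,8E,10E,12E,14E)-2,7,11,15,19-pentamethylicosa-2,4,6,8,10,12,14,18-octaen-1-ol
Conditions: NaBH4, EtOH/THF, 0 °C
Reagents that add atoms: none
Why: Borohydride 1,2-reduction of the polyenal gives the primary allylic alcohol without affecting the polyene.

Step 18
Reactants: 30 (2E,4E,6E,8E,10E,12E,14E)-2,7,11,15,19-pentamethylicosa-2,4,6,8,10,12,14,18-octaen-1-ol
Product: 31 [(2E,4E,6E,8E,10E,12E,14E)-2,7,11,15,19-pentamethylicosa-2,4,6,8,10,12,14,18-octaen-1-yl]triphenylphosphonium bromide
Conditions: PPh3·HBr, CH2Cl2/MeOH, 0 °C to rt, dark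
Reagents that add atoms: triphenylphosphine hydrobromide, [Br-].c1ccc(cc1)[PH+](c1ccccc1)c1ccccc1
Why: As in step 15, acid-promoted ionisation of the allylic alcohol and capture by triphenylphosphine at the primary terminus gives the polyenyl phosphonium salt (the method used for retinyl and apocarotenyl Wittig salts).

Step 19
Reactants: 31 [(2E,4E,6E,8E,10E,12E,14E)-2,7,11,15,19-pentamethylicosa-2,4,6,8,10,12,14,18-octaen-1-yl]triphenylphosphonium bromide; 23 (2E,4E)-3-methyl-5-[(1R,2R,5R)-2-methyl-2-[(triethylsilyl)oxy]-5-{2-[(triethylsilyl)oxy]propan-2-yl}cyclopentyl]penta-2,4-dienal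
Product: 34 (all-E)-(2R,5R,6R)-2,6-cyclolycopene-1,5-diol 1,5-bis(triethylsilyl) ether, via phosphorus ylide 32 (not isolated), via 11Z olefin isomer 33 (not isolated)
Conditions: NaOMe, MeOH/CH2Cl2, 0 °C to rt; then heptane, 90 °C, N2, dark
Reagents that add atoms: none
Why: Wittig olefination of the polyenyl ylide with the dienal forms C11=C12 and completes the C40 skeleton, the hindered 11Z isomer formed alongside being converted thermally into the all-E polyene (standard carotenoid practice), while the silyl ethers keep the tertiary hydroxyls from adding to the dienal under base.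

Step 20
Reactants: 34 (all-E)-(2R,5R,6R)-2,6-cyclolycopene-1,5-diol 1,5-bis(triethylsilyl) ether
Product: 35 (all-E)-(2R,5R,6R)-2,6-cyclolycopene-1,5-diol (CNP0169920.2)
Conditions: Bu4NF, THF, rt to 40 °C, N2, dark
Reagents that add atoms: none
Why: Fluoride-mediated desilylation removes both tertiary triethylsilyl ethers under non-acidic conditions that the polyene and the homoallylic C5 carbinol tolerate, giving the target with its three stereocentres as set in steps 2 and 8.

Compound list
1 | 2-methylfuran | Cc1ccco1 | starting material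
2 | 2-(benzyloxy)acetaldehyde | O=CCOCc1ccccc1 | starting material
3 | 5-methyl-2-furyllithium | [Li]c1ccc(C)o1 | intermediate (not isolated)
4 | rac-2-(benzyloxy)-1-(5-methylfuran-2-yl)ethan-1-ol | Cc1ccc(o1)C(O)COCc1ccccc1 | intermediate
5 | 2-(benzyloxy)-1-(5-methylfuran-2-yl)ethylium (furfuryl cation) | Cc1ccc(o1)[CH+]COCc1ccccc1 | intermediate (not isolated)
6 | (3Z,5Z)-7-(benzyloxy)-2,5-dihydroxyhepta-3,5-dien-2-ylium (hydroxypentadienyl cation, CH2OBn outside) | C[C+](O)/C=C\C(O)=C\COCc1ccccc1 | intermediate (not isolated)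
7 | (4R,5S)-5-[(benzyloxy)methyl]-4-hydroxy-4-methylcyclopent-2-en-1-one | O=C1C=C[C@@](C)(O)[C@@H]1COCc1ccccc1 | intermediate
8 | (4R,5S)-5-[(benzyloxy)methyl]-4-methyl-4-[(triethylsilyl)oxy]cyclopent-2-en-1-one | O=C1C=C[C@@](C)(O[Si](CC)(CC)CC)[C@@H]1COCc1ccccc1 | intermediate
9 | (2S,3R)-2-[(benzyloxy)methyl]-3-methyl-3-[(triethylsilyl)oxy]cyclopentan-1-one | O=C1CC[C@@](C)(O[Si](CC)(CC)CC)[C@@H]1COCc1ccccc1 | intermediate
10 | lithium (4R,5R)-5-[(benzyloxy)methyl]-4-methyl-4-[(triethylsilyl)oxy]cyclopent-1-en-1-olate | [Li]OC1=CC[C@@](C)(O[Si](CC)(CC)CC)[C@@H]1COCc1ccccc1 | intermediate (not isolated)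
11 | (4R,5S)-5-[(benzyloxy)methyl]-4-methyl-4-[(triethylsilyl)oxy]cyclopent-1-en-1-yl trifluoromethanesulfonate | O=S(=O)(OC1=CC[C@@](C)(O[Si](CC)(CC)CC)[C@@H]1COCc1ccccc1)C(F)(F)F | intermediate
12 | methyl (4R,5S)-5-[(benzyloxy)methyl]-4-methyl-4-[(triethylsilyl)oxy]cyclopent-1-ene-1-carboxylate | COC(=O)C1=CC[C@@](C)(O[Si](CC)(CC)CC)[C@@H]1COCc1ccccc1 | intermediate
13 | methyl (2S,3R)-2-(hydroxymethyl)-3-methyl-3-[(triethylsilyl)oxy]cyclopentane-1-carboxylate, C1 epimer mixture (C1 left undefined) | COC(=O)C1CC[C@@](C)(O[Si](CC)(CC)CC)[C@@H]1CO | intermediate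
14 | (3aS,4R,6aR)-4-methyl-4-[(triethylsilyl)oxy]hexahydro-1H-cyclopenta[c]furan-1-one (cis-fused lactone) | O=C1OC[C@@H]2[C@H]1CC[C@@]2(C)O[Si](CC)(CC)CC | intermediate
15 | lithium alkoxide of 1-[(1R,2S,3R)-2-(hydroxymethyl)-3-methyl-3-[(triethylsilyl)oxy]cyclopentyl]ethan-1-one | [Li]OC[C@@H]1[C@H](C(C)=O)CC[C@@]1(C)O[Si](CC)(CC)CC | intermediate (not isolated)
16 | 2-[(1R,2S,3R)-2-(hydroxymethyl)-3-methyl-3-[(triethylsilyl)oxy]cyclopentyl]propan-2-ol | OC[C@@H]1[C@H](C(C)(C)O)CC[C@@]1(C)O[Si](CC)(CC)CC | intermediate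
17 | (1R,2S,3R)-3-methyl-3-[(triethylsilyl)oxy]-1-{2-[(triethylsilyl)oxy]propan-2-yl}-2-{[(triethylsilyl)oxy]methyl}cyclopentane | CC[Si](CC)(CC)OC[C@@H]1[C@H](C(C)(C)O[Si](CC)(CC)CC)CC[C@@]1(C)O[Si](CC)(CC)CC | intermediate
18 | (1R,2R,5R)-2-methyl-2-[(triethylsilyl)oxy]-5-{2-[(triethylsilyl)oxy]propan-2-yl}cyclopentane-1-carbaldehyde | O=C[C@@H]1[C@H](C(C)(C)O[Si](CC)(CC)CC)CC[C@@]1(C)O[Si](CC)(CC)CC | intermediate
19 | diethyl [(2E)-3-cyano-2-methylprop-2-en-1-yl]phosphonate | CCOP(=O)(OCC)C/C(C)=C/C#N | starting material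
20 | lithium salt of the carbanion of 19 | [Li+].CCOP(=O)(OCC)[CH-]/C(C)=C/C#N | intermediate (not isolated)
21 | (2E,4E)-3-methyl-5-[(1R,2R,5R)-2-methyl-2-[(triethylsilyl)oxy]-5-{2-[(triethylsilyl)oxy]propan-2-yl}cyclopentyl]penta-2,4-dienenitrile | N#C/C=C(C)/C=C/[C@@H]1[C@H](C(C)(C)O[Si](CC)(CC)CC)CC[C@@]1(C)O[Si](CC)(CC)CC | intermediate
22 | N-(diisobutylaluminio) imine of 23 | CC(C)C[Al](CC(C)C)N=C/C=C(C)/C=C/[C@@H]1[C@H](C(C)(C)O[Si](CC)(CC)CC)CC[C@@]1(C)O[Si](CC)(CC)CC | intermediate (not isolated)
23 | (2E,4E)-3-methyl-5-[(1R,2R,5R)-2-methyl-2-[(triethylsilyl)oxy]-5-{2-[(triethylsilyl)oxy]propan-2-yl}cyclopentyl]penta-2,4-dienal | O=C/C=C(C)/C=C/[C@@H]1[C@H](C(C)(C)O[Si](CC)(CC)CC)CC[C@@]1(C)O[Si](CC)(CC)CC | intermediate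
24 | pseudoionone, (3E,5E)-6,10-dimethylundeca-3,5,9-trien-2-one | CC(C)=CCC/C(C)=C/C=C/C(C)=O | starting material
25 | rac-(4E,6E)-3,7,11-trimethyldodeca-1,4,6,10-tetraen-3-ol | CC(C)=CCC/C(C)=C/C=C/C(C)(O)C=C | intermediate
26 | [(2E,4E,6E)-3,7,11-trimethyldodeca-2,4,6,10-tetraen-1-yl]triphenylphosphonium bromide | CC(C)=CCC/C(C)=C/C=C/C(C)=C/C[P+](c1ccccc1)(c1ccccc1)c1ccccc1.[Br-] | intermediate
27 | (2E,4E,6E)-2,7-dimethylocta-2,4,6-trienedial (C10 dialdehyde) | O=C/C(C)=C/C=C/C=C(C)/C=O | starting material
28 | [(2E,4E,6E)-3,7,11-trimethyldodeca-2,4,6,10-tetraen-1-ylidene]triphenylphosphorane | CC(C)=CCC/C(C)=C/C=C/C(C)=C/C=P(c1ccccc1)(c1ccccc1)c1ccccc1 | intermediate (not isolated)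
29 | (2E,4E,6E,8E,10E,12E,14E)-2,7,11,15,19-pentamethylicosa-2,4,6,8,10,12,14,18-octaenal (C25 aldehyde) | CC(C)=CCC/C(C)=C/C=C/C(C)=C/C=C/C(C)=C/C=C/C=C(C)/C=O | intermediate
30 | (2E,4E,6E,8E,10E,12E,14E)-2,7,11,15,19-pentamethylicosa-2,4,6,8,10,12,14,18-octaen-1-ol | CC(C)=CCC/C(C)=C/C=C/C(C)=C/C=C/C(C)=C/C=C/C=C(C)/CO | intermediate
31 | [(2E,4E,6E,8E,10E,12E,14E)-2,7,11,15,19-pentamethylicosa-2,4,6,8,10,12,14,18-octaen-1-yl]triphenylphosphonium bromide | CC(C)=CCC/C(C)=C/C=C/C(C)=C/C=C/C(C)=C/C=C/C=C(C)/C[P+](c1ccccc1)(c1ccccc1)c1ccccc1.[Br-] | intermediate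
32 | ylide of 31, [(all-E)-2,7,11,15,19-pentamethylicosa-2,4,6,8,10,12,14,18-octaen-1-ylidene]triphenylphosphorane | CC(C)=CCC/C(C)=C/C=C/C(C)=C/C=C/C(C)=C/C=C/C=C(C)/C=P(c1ccccc1)(c1ccccc1)c1ccccc1 | intermediate (not isolated)
33 | (11Z)-isomer of 34 | CC(C)=CCC/C(C)=C/C=C/C(C)=C/C=C/C(C)=C/C=C/C=C(C)/C=C\C=C(C)\C=C\[C@@H]1[C@H](C(C)(C)O[Si](CC)(CC)CC)CC[C@@]1(C)O[Si](CC)(CC)CC | intermediate (not isolated)
34 | (all-E)-(2R,5R,6R)-2,6-cyclolycopene-1,5-diol 1,5-bis(triethylsilyl) ether | CC(C)=CCC/C(C)=C/C=C/C(C)=C/C=C/C(C)=C/C=C/C=C(C)/C=C/C=C(C)/C=C/[C@@H]1[C@H](C(C)(C)O[Si](CC)(CC)CC)CC[C@@]1(C)O[Si](CC)(CC)CC | intermediate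
35 | (all-E)-(2R,5R,6R)-2,6-cyclolycopene-1,5-diol (CNP0169920.2) | CC(C)=CCC/C(C)=C/C=C/C(C)=C/C=C/C(C)=C/C=C/C=C(C)/C=C/C=C(C)/C=C/[C@@H]1[C@H](C(C)(C)O)CC[C@@]1(C)O | target

Total step count: 20. Longest linear sequence: 15 steps (steps 1 to 13, then 19 and 20); the polyene branch (steps 14 to 18) joins at step 19.

Steps most likely to fail

Step 2 (Proposed new method). The β-alkoxy carbinol may ionise too slowly under the chiral acid, and water may compete for hydrogen bonding to the anion so that the conrotation is poorly biased. Closure may also occur with methyl outside (wrong diastereomer), or the open cation may leak to the acyclic ene-dione. Fallback: setting out from 4, the established racemic rearrangement with ZnCl2 in aqueous acetone at reflux would give rac-trans-5-[(benzyloxy)methyl]-4-hydroxy-4-methylcyclopent-2-en-1-one F1. Its enantiomers are separated by preparative chromatography on a chiral stationary phase, and the (4R,5S) antipode comes back to the route as 7.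

Step 12. The phosphonate anion may enolise the hindered α-branched aldehyde instead of adding to it, which would epimerise C6 or expel the C5 silyloxy group by β-elimination. Fallback: setting out from 18, a base-free Wittig reaction with the stabilised ylide 1-(triphenylphosphoranylidene)propan-2-one (toluene, 90 °C) would give (3E)-4-[(1R,2R,5R)-2-methyl-2-[(triethylsilyl)oxy]-5-{2-[(triethylsilyl)oxy]propan-2-yl}cyclopentyl]but-3-en-2-one F2. Horner–Wadsworth–Emmons reaction of this methyl ketone with diethyl cyanomethylphosphonate and NaH in THF, with separation of the 9E isomer, then comes back to the route at 21.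

Step 5. Regiocontrol of the enolisation may be lost through proton transfer to the C6 enolate, followed by expulsion of the C5 silyloxy or C7 benzyloxy group. Fallback: setting out from 8 and bypassing 9, 1,4-hydrosilylation with PhMe2SiH catalysed by RhCl(PPh3)3 would give {[(4R,5S)-5-[(benzyloxy)methyl]-4-methyl-4-[(triethylsilyl)oxy]cyclopent-1-en-1-yl]oxy}dimethyl(phenyl)silane F3, in which the C2=C3 enol ether is fixed by the hydride addition. Cleavage with MeLi regenerates enolate 10 regiospecifically, and trapping with PhNTf2 comes back to the route at 11.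

Further compounds
F1 | step 2 | rac-trans-5-[(benzyloxy)methyl]-4-hydroxy-4-methylcyclopent-2-en-1-one (equimolar 7 and its enantiomer) | O=C1C=C[C@@](C)(O)[C@@H]1COCc1ccccc1.O=C1C=C[C@](C)(O)[C@H]1COCc1ccccc1
F2 | step 12 | (3E)-4-[(1R,2R,5R)-2-methyl-2-[(triethylsilyl)oxy]-5-{2-[(triethylsilyl)oxy]propan-2-yl}cyclopentyl]but-3-en-2-one | CC(=O)/C=C/[C@@H]1[C@H](C(C)(C)O[Si](CC)(CC)CC)CC[C@@]1(C)O[Si](CC)(CC)CC
F3 | step 5 | {[(4R,5S)-5-[(benzyloxy)methyl]-4-methyl-4-[(triethylsilyl)oxy]cyclopent-1-en-1-yl]oxy}dimethyl(phenyl)silane | C[Si](C)(OC1=CC[C@@](C)(O[Si](CC)(CC)CC)[C@@H]1COCc1ccccc1)c1ccccc1
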